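**Retrosynthetic overview**
- Stypandrol ⇐ its 8,8'-di-O-methyl ether (O-demethylation last).
- Both acetyl/methyl-bearing A rings ⇐ one twofold phthalide-anion annulation of a 6,6'-biphthalide with (E)-pent-3-en-2-one. The lithiated lactone carbon (a polarity-inverted benzylic C–O carbon) attacks the enone β-carbon (C4–C3), Dieckmann closure makes C2–C1, and dehydration aromatises.
- 6,6'-Biphthalide ⇐ biphenyl-3,3'-bis(diethylamide) by amide-directed ortho-lithiation, hydroxymethylation and lactonisation.
- Bis-amide ⇐ 2,2'-dimethoxybiphenyl by methoxy-directed 3,3'-dilithiation and carbamoylation; the 7,7' biaryl bond is bought, not made.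
- Ring order: B/B' rings (starting material) → two lactone rings → A/A' rings, both formed in the same operation.

Assumption: the target has no stereocentre and its 7,7' axis has only OH and H as ortho substituents on each ring, so it rotates freely and the compound is achiral; 2,2'-dimethoxybiphenyl is taken as a catalogue chemical.

**Step 1**
Reactants: 1 2,2'-dimethoxy-1,1'-biphenyl
Product: 3 N,N,N',N'-tetraethyl-2,2'-dimethoxybiphenyl-3,3'-dicarboxamide, via 3,3'-dilithio-2,2'-dimethoxybiphenyl 2 (not isolated)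
Conditions: n-BuLi (2.6 equiv), TMEDA, Et2O, 0 °C → rt; then added to ClCONEt2 (3 equiv), THF, −78 °C → rt
Reagents that add atoms: N,N-diethylcarbamoyl chloride, CCN(CC)C(Cl)=O
Why: Methoxy-directed ortho-metalation can only occur at C3/C3' (the other ortho position of each OMe is the biaryl carbon), and the aryllithium then undergoes acyl substitution on the carbamoyl chloride, inverse addition at −78 °C suppressing ketone formation.

**Step 2**
Reactants: 3 N,N,N',N'-tetraethyl-2,2'-dimethoxybiphenyl-3,3'-dicarboxamide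
Product: 6 7,7'-dimethoxy-6,6'-biphthalide (7,7'-dimethoxy-6,6'-biisobenzofuran-1,1'(3H,3'H)-dione), via 4,4'-dilithio-diamide 4 (not isolated), via 4,4'-bis(hydroxymethyl)-diamide 5 (not isolated)
Conditions: s-BuLi (2.6 equiv), TMEDA, THF, −78 °C; monomeric CH2O (THF solution from cracked paraformaldehyde), −78 °C → rt; then 6 M HCl, 70 °C
Reagents that add atoms: formaldehyde, C=O
Why: Amide-directed ortho-lithiation (Beak–Snieckus) goes to the only free ortho position of each amide (C4/C4'), the aryllithium adds to formaldehyde, and under acid the benzylic alcohol displaces diethylamine from the neighbouring amide (lactonisation).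

**Step 3**
Reactants: 6 7,7'-dimethoxy-6,6'-biphthalide; 7 (E)-pent-3-en-2-one
Product: 10 stypandrol 8,8'-di-O-methyl ether (2,2'-diacetyl-8,8'-dimethoxy-3,3'-dimethyl-7,7'-binaphthalene-1,1'-diol), via dilithium bis-phthalide enolate 8 (not isolated), via bis(4-hydroxy-1-tetralone) adduct 9 (not isolated)
Conditions: LDA (2.2 equiv, commercial solution), THF, −78 °C, 20 min; 7 (3 equiv), −78 °C → rt; then HCl (4 M in dioxane, excess), 50 °C, same flask
Reagents that add atoms: none
Why: Twofold phthalide-anion annulation (Sammes type, the cyanide-free relative of the Hauser–Kraus annulation): the lithiated lactone carbon, an α-acyloxybenzyl carbanion with polarity inverted relative to its normal role as a benzylic C–O electrophile, adds 1,4 to the electrophilic β-carbon of the enone, the ketone enolate closes onto the lactone carbonyl (Dieckmann), and acid dehydration of the benzylic alcohol is driven by aromatisation, which erases the unselectively formed sp3 centres of 9.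

**Step 4**
Reactants: 10 stypandrol 8,8'-di-O-methyl ether
Product: 11 stypandrol (2,2'-diacetyl-3,3'-dimethyl-7,7'-binaphthalene-1,1',8,8'-tetrol)
Conditions: BBr3 (8 equiv), CH2Cl2, −78 °C → rt, Ar; degassed H2O/MeOH work-up
Reagents that add atoms: none
Why: BBr3 ether cleavage (boron activates the ether oxygen, bromide attacks the methyl group by SN2); the aryl ketones and naphthols are inert, the boron chelates hydrolyse on work-up, and no stereo-element has to be set.

**Compound list**
1 | 2,2'-dimethoxy-1,1'-biphenyl | COc1ccccc1-c1ccccc1OC | starting material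
2 | 3,3'-dilithio-2,2'-dimethoxybiphenyl | COc1c([Li])cccc1-c1cccc([Li])c1OC | intermediate
3 | N,N,N',N'-tetraethyl-2,2'-dimethoxybiphenyl-3,3'-dicarboxamide | CCN(CC)C(=O)c1cccc(-c2cccc(C(=O)N(CC)CC)c2OC)c1OC | intermediate
4 | 4,4'-dilithio derivative of 3 | CCN(CC)C(=O)c1c([Li])ccc(-c2ccc([Li])c(C(=O)N(CC)CC)c2OC)c1OC | intermediate
5 | N,N,N',N'-tetraethyl-4,4'-bis(hydroxymethyl)-2,2'-dimethoxybiphenyl-3,3'-dicarboxamide | CCN(CC)C(=O)c1c(CO)ccc(-c2ccc(CO)c(C(=O)N(CC)CC)c2OC)c1OC | intermediate
6 | 7,7'-dimethoxy-6,6'-biisobenzofuran-1,1'(3H,3'H)-dione | COc1c(-c2ccc3c(c2OC)C(=O)OC3)ccc2c1C(=O)OC2 | intermediate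
7 | (E)-pent-3-en-2-one | C/C=C/C(C)=O | starting material
8 | dilithium enolate of 6 (C3/C3' carbanion, drawn as the bis(isobenzofuran-1-olate)) | COc1c(-c2ccc3coc(O[Li])c3c2OC)ccc2coc(O[Li])c12 | intermediate
9 | 2,2'-diacetyl-4,4'-dihydroxy-8,8'-dimethoxy-3,3'-dimethyl-3,3',4,4'-tetrahydro-7,7'-binaphthalene-1,1'(2H,2'H)-dione (diastereomer mixture; C2/C3/C4 configurations uncontrolled and erased on aromatisation) | CC(=O)C1C(C)C(O)c2ccc(-c3ccc4c(c3OC)C(=O)C(C(C)=O)C(C)C4O)c(OC)c2C1=O | intermediate
10 | stypandrol 8,8'-di-O-methyl ether | CC(=O)c1c(C)cc2ccc(-c3ccc4cc(C)c(C(C)=O)c(O)c4c3OC)c(OC)c2c1O | intermediate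
11 | stypandrol | CC(=O)c1c(C)cc2ccc(-c3ccc4cc(C)c(C(C)=O)c(O)c4c3O)c(O)c2c1O | target

**Totals and risks**
Total step count: 4. Longest linear sequence: 4 (fully linear; 7 is bought).

Most likely to fail, in order:

1. Step 3 (twofold annulation). The enolisable enone may be deprotonated by the phthalide anion instead of adding it, or the bis-anion may self-condense. Fallback, from 6 back to 10: generate 8 as before but trap it with (E)-but-2-enenitrile, which has no acidic α'-hydrogens. Michael addition, Dieckmann closure and HCl quench give the bis(2-cyano-4-hydroxy-1-tetralone) adduct F1. Acid dehydration gives 1,1'-dihydroxy-8,8'-dimethoxy-3,3'-dimethyl-7,7'-binaphthalene-2,2'-dicarbonitrile F2. Excess MeMgBr (PhMe–THF, 70 °C) adds once to each nitrile to form the bis(N-H ketimine) F3 (present as its magnesium salt), and aqueous HCl hydrolyses it to 10. The acetyl group is thus built from a nitrile carbon plus a methyl nucleophile instead of arriving with the enone.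

2. Step 2 (double lithiation next to twisted amides, then lactonisation). Fallback, from 1 back to 6: lithiate 1 to 2 as in step 1 but quench with CO2 to give 2,2'-dimethoxybiphenyl-3,3'-dicarboxylic acid F4. Then Pd(OAc)2 (10 mol %), K2HPO4, CH2Br2, 140 °C effects carboxylate-directed ortho C–H alkylation and in-situ SN2 lactonisation to 6. This replaces the organolithium chemistry by Pd(II) C–H activation and skips the amide.

3. Step 4 (demethylation of hindered peri-methoxy groups to an oxidation-sensitive tetraol). Fallback, from 6 back to 11: remove the methyl groups at the robust lactone stage with BBr3 to give 7,7'-dihydroxy-6,6'-biphthalide F5, and re-protect with MOMCl/i-Pr2NEt as the bis(methoxymethyl) ether F6. LDA then gives the dilithium enolate F7, and 7 adds as in step 3 to give the MOM-protected bis(4-hydroxy-1-tetralone) adduct F8. Methanolic HCl (50 °C) dehydrates and removes both acetals in the same operation, giving 11 without any late ether cleavage.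

**Further compounds**
F1 | step 3 | 4,4'-dihydroxy-8,8'-dimethoxy-3,3'-dimethyl-1,1'-dioxo-1,1',2,2',3,3',4,4'-octahydro-7,7'-binaphthalene-2,2'-dicarbonitrile (diastereomer mixture) | CC1C(C#N)C(=O)c2c(OC)c(-c3ccc4c(c3OC)C(=O)C(C#N)C(C)C4O)ccc2C1O
F2 | step 3 | 1,1'-dihydroxy-8,8'-dimethoxy-3,3'-dimethyl-7,7'-binaphthalene-2,2'-dicarbonitrile | Cc1cc2ccc(-c3ccc4cc(C)c(C#N)c(O)c4c3OC)c(OC)c2c(O)c1C#N
F3 | step 3 | 2,2'-bis(1-iminoethyl)-8,8'-dimethoxy-3,3'-dimethyl-7,7'-binaphthalene-1,1'-diol | CC(=N)c1c(C)cc2ccc(-c3ccc4cc(C)c(C(C)=N)c(O)c4c3OC)c(OC)c2c1O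
F4 | step 2 | 2,2'-dimethoxybiphenyl-3,3'-dicarboxylic acid | COc1c(C(=O)O)cccc1-c1cccc(C(=O)O)c1OC
F5 | step 4 | 7,7'-dihydroxy-6,6'-biisobenzofuran-1,1'(3H,3'H)-dione | O=C1OCc2ccc(-c3ccc4c(c3O)C(=O)OC4)c(O)c21
F6 | step 4 | 7,7'-bis(methoxymethoxy)-6,6'-biisobenzofuran-1,1'(3H,3'H)-dione | COCOc1c(-c2ccc3c(c2OCOC)C(=O)OC3)ccc2c1C(=O)OC2
F7 | step 4 | dilithium enolate of F6 | COCOc1c(-c2ccc3coc(O[Li])c3c2OCOC)ccc2coc(O[Li])c12
F8 | step 4 | 2,2'-diacetyl-4,4'-dihydroxy-8,8'-bis(methoxymethoxy)-3,3'-dimethyl-3,3',4,4'-tetrahydro-7,7'-binaphthalene-1,1'(2H,2'H)-dione (diastereomer mixture) | CC(=O)C1C(C)C(O)c2ccc(-c3ccc4c(c3OCOC)C(=O)C(C(C)=O)C(C)C4O)c(OCOC)c2C1=O
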